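## Retrosynthetic overview

1. Target 17 ⇐ diacetate 16 by lipase-catalysed removal of the two B-ring acetates (last step, neutral pH).
2. 16 ⇐ chromone 9 + boronic acid 15 by Rh(I)/(S)-bisphosphine asymmetric 1,4-arylation, which sets C2, the only stereocentre.
3. 9 ⇐ O-prenyl ether 6 by Eu(III) para-Claisen–Cope rearrangement (prenyl O5 → C8) ⇐ 5-hydroxy-7-methoxychromone 4.
4. 4 ⇐ acetophenone 1 by enaminone annulation; 15 ⇐ 4-bromocatechol 10 by acetylation, Miyaura borylation and pinacol cleavage.
5. Ring order: A ring bought → pyranone ring closed (step 1) → B ring attached (step 7), which also saturates the pyranone to the flavanone.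

Assumption: the (S)-biaryl bisphosphine gives 2S on chromone 9, the same sense as (S)-BINAP giving (S)-3-arylcyclohexanones; if chiral HPLC/CD shows the opposite, the (R)-ligand is used.

## Route

Step 1
Reactants: 1 1-(2,6-dihydroxy-4-methoxyphenyl)ethan-1-one; 2 N,N-dimethylformamide dimethyl acetal
Product: 4 5-hydroxy-7-methoxy-4H-chromen-4-one, via enaminone 3 (not isolated)
Conditions: DMF-DMA (2.5 equiv), toluene, 95 °C; then conc. HCl, CH2Cl2, 40 °C
Reagents that add atoms: N,N-dimethylformamide dimethyl acetal, COC(OC)N(C)C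
Why: The methyl ketone condenses with the amide acetal to the enaminone, and acid then drives O-addition/elimination of dimethylamine (enaminone chromone annulation); the two phenols of 1 are equivalent, so only one chromone can form and the other OH becomes the chelated 5-OH.

Step 2
Reactants: 4 5-hydroxy-7-methoxy-4H-chromen-4-one; 5 1-bromo-3-methylbut-2-ene (prenyl bromide)
Product: 6 7-methoxy-5-[(3-methylbut-2-en-1-yl)oxy]-4H-chromen-4-one
Conditions: prenyl bromide (1.5 equiv), K2CO3, DMF, 50 °C
Reagents that add atoms: prenyl bromide, CC(C)=CCBr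
Why: Williamson etherification of the only phenol; K2CO3 in DMF breaks the 5-OH···O=C4 chelate and the allylic bromide alkylates on oxygen.

Step 3
Reactants: 6 7-methoxy-5-[(3-methylbut-2-en-1-yl)oxy]-4H-chromen-4-one
Product: 9 5-hydroxy-7-methoxy-8-(3-methylbut-2-en-1-yl)-4H-chromen-4-one, via ortho-Claisen dienone 7 (not isolated), via Cope dienone 8 (not isolated)
Conditions: Eu(fod)3 (10 mol %), NaHCO3, PhCl, 85 °C
Reagents that add atoms: none
Why: Eu(III) chelation of O5/C4=O accelerates the aromatic Claisen rearrangement to C6, and the crowded 6-(1,1-dimethylallyl) dienone moves on by a Cope shift to C8 before tautomerising (para-Claisen–Cope), so a linear prenyl ends up at C8 and the 5-OH is regenerated; this is an isomerisation and nothing is split off.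

Step 4
Reactants: 10 4-bromobenzene-1,2-diol; 11 acetic anhydride
Product: 12 4-bromo-1,2-phenylene diacetate
Conditions: Ac2O, pyridine, DMAP (cat.), CH2Cl2, 0 °C to rt
Reagents that add atoms: acetic anhydride, CC(=O)OC(C)=O
Why: DMAP-catalysed O-acetylation of both phenols installs the ester groups that the lipase will later remove.

Step 5
Reactants: 12 4-bromo-1,2-phenylene diacetate; 13 bis(pinacolato)diboron
Product: 14 4-(4,4,5,5-tetramethyl-1,3,2-dioxaborolan-2-yl)-1,2-phenylene diacetate
Conditions: B2pin2, PdCl2(dppf)·CH2Cl2 (3 mol %), KOAc, 1,4-dioxane, 85 °C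
Reagents that add atoms: bis(pinacolato)diboron, CC1(C)OB(OC1(C)C)B1OC(C)(C)C(C)(C)O1
Why: Miyaura borylation at the only C–Br bond; anhydrous KOAc is too weak a base to cleave the aryl acetates.

Step 6
Reactants: 14 4-(4,4,5,5-tetramethyl-1,3,2-dioxaborolan-2-yl)-1,2-phenylene diacetate
Product: 15 (3,4-diacetoxyphenyl)boronic acid
Conditions: NaIO4, THF/H2O (4:1), rt; then 1 M HCl, rt
Reagents that add atoms: water, O
Why: Hydrolysis of the boronate is pulled to completion by periodate cleavage of the released pinacol (oxidative pinacol boronate deprotection), and the mildly acidic medium leaves the aryl acetates intact.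

Step 7
Reactants: 9 5-hydroxy-7-methoxy-8-(3-methylbut-2-en-1-yl)-4H-chromen-4-one; 15 (3,4-diacetoxyphenyl)boronic acid
Product: 16 4-[(2S)-5-hydroxy-7-methoxy-8-(3-methylbut-2-en-1-yl)-4-oxo-3,4-dihydro-2H-chromen-2-yl]-1,2-phenylene diacetate
Conditions: [Rh(OH)(cod)]2 (2.5 mol %), (S)-MeO-F12-BIPHEP [(S)-2,2'-bis(bis(3,4,5-trifluorophenyl)phosphino)-6,6'-dimethoxybiphenyl] (5.5 mol %), 15 (3 equiv), toluene/H2O (10:1), 35 °C, no added base
Reagents that add atoms: none
Why: Hayashi–Miyaura asymmetric 1,4-addition, in which the aryl–Rh(I) species bearing the (S)-bisphosphine adds across C2=C3 on one enantioface and water protonates the oxa-π-allyl rhodium, setting C2 as S; the base-free, low-temperature conditions keep the acetates on and avoid retro-oxa-Michael opening, the trisubstituted prenyl alkene is inert, and the chelated 5-OH activates the enone.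

Step 8
Reactants: 16 4-[(2S)-5-hydroxy-7-methoxy-8-(3-methylbut-2-en-1-yl)-4-oxo-3,4-dihydro-2H-chromen-2-yl]-1,2-phenylene diacetate
Product: 17 (2S)-2-(3,4-dihydroxyphenyl)-5-hydroxy-7-methoxy-8-(3-methylbut-2-en-1-yl)-2,3-dihydro-4H-chromen-4-one
Conditions: lipase (triacylglycerol lipase, a serine hydrolase; immobilised Burkholderia cepacia lipase), n-BuOH (10 equiv), THF, 45 °C
Reagents that add atoms: none
Why: The lipase transfers both phenolic acetyl groups to n-butanol through its acyl-enzyme intermediate at neutral pH (enzymatic transesterification), so the base-labile C2 stereocentre and the acid-sensitive prenyl group are untouched.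

## Compound list

1 | 1-(2,6-dihydroxy-4-methoxyphenyl)ethan-1-one | CC(=O)c1c(O)cc(OC)cc1O | starting material
2 | N,N-dimethylformamide dimethyl acetal | COC(OC)N(C)C | starting material
3 | (E)-1-(2,6-dihydroxy-4-methoxyphenyl)-3-(dimethylamino)prop-2-en-1-one | CN(C)/C=C/C(=O)c1c(O)cc(OC)cc1O | intermediate
4 | 5-hydroxy-7-methoxy-4H-chromen-4-one | COc1cc(O)c2c(c1)occc2=O | intermediate
5 | 1-bromo-3-methylbut-2-ene | CC(C)=CCBr | starting material
6 | 7-methoxy-5-[(3-methylbut-2-en-1-yl)oxy]-4H-chromen-4-one | COc1cc(OCC=C(C)C)c2c(c1)occc2=O | intermediate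
7 | 7-methoxy-6-(2-methylbut-3-en-2-yl)-4H-chromene-4,5(6H)-dione (racemic at C6, transient) | COC1=CC2=C(C(=O)C=CO2)C(=O)C1C(C)(C)C=C | intermediate
8 | 7-methoxy-8-(3-methylbut-2-en-1-yl)-4H-chromene-4,5(8H)-dione (racemic at C8, transient) | COC1=CC(=O)C2=C(OC=CC2=O)C1CC=C(C)C | intermediate
9 | 5-hydroxy-7-methoxy-8-(3-methylbut-2-en-1-yl)-4H-chromen-4-one | COc1cc(O)c2c(c1CC=C(C)C)occc2=O | intermediate
10 | 4-bromobenzene-1,2-diol | Oc1ccc(Br)cc1O | starting material
11 | acetic anhydride | CC(=O)OC(C)=O | starting material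
12 | 4-bromo-1,2-phenylene diacetate | CC(=O)Oc1ccc(Br)cc1OC(C)=O | intermediate
13 | bis(pinacolato)diboron | CC1(C)OB(OC1(C)C)B1OC(C)(C)C(C)(C)O1 | starting material
14 | 4-(4,4,5,5-tetramethyl-1,3,2-dioxaborolan-2-yl)-1,2-phenylene diacetate | CC(=O)Oc1ccc(cc1OC(C)=O)B1OC(C)(C)C(C)(C)O1 | intermediate
15 | (3,4-diacetoxyphenyl)boronic acid | CC(=O)Oc1ccc(cc1OC(C)=O)B(O)O | intermediate
16 | 4-[(2S)-5-hydroxy-7-methoxy-8-(3-methylbut-2-en-1-yl)-4-oxo-3,4-dihydro-2H-chromen-2-yl]-1,2-phenylene diacetate | COc1cc(O)c2c(c1CC=C(C)C)O[C@H](c1ccc(OC(C)=O)c(OC(C)=O)c1)CC2=O | intermediate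
17 | (2S)-2-(3,4-dihydroxyphenyl)-5-hydroxy-7-methoxy-8-(3-methylbut-2-en-1-yl)-2,3-dihydro-4H-chromen-4-one | COc1cc(O)c2c(c1CC=C(C)C)O[C@H](c1ccc(O)c(O)c1)CC2=O | target

## Summary

Total steps: 8. Longest linear sequence: 5 steps (1 → 4 → 6 → 9 → 16 → 17; the branch 10 → 12 → 14 → 15 → 16 → 17 is also 5).

Three steps most likely to fail:

**Step 7 (asymmetric arylation of 9).** The free 5-OH, the electron-rich chromone and the 8-substituent may slow the addition or lower the ee. Fallback: change the order of events. The same Rh/(S)-bisphosphine arylation with 15 is run on the O-prenyl chromone 6, a neutral 5,7-dialkoxychromone with no acidic OH, to give 4-[(2S)-7-methoxy-5-[(3-methylbut-2-en-1-yl)oxy]-4-oxo-3,4-dihydro-2H-chromen-2-yl]-1,2-phenylene diacetate F1. The Eu(fod)3/NaHCO3 para-Claisen–Cope (PhCl, 60–85 °C) is then carried out on this flavanone. It passes through the ortho-Claisen dienone 4-[(2S)-7-methoxy-6-(2-methylbut-3-en-2-yl)-4,5-dioxo-3,4,5,6-tetrahydro-2H-chromen-2-yl]-1,2-phenylene diacetate F2 and the Cope dienone 4-[(2S)-7-methoxy-8-(3-methylbut-2-en-1-yl)-4,5-dioxo-3,4,5,8-tetrahydro-2H-chromen-2-yl]-1,2-phenylene diacetate F3, neither isolated. The fallback sets out from 6 (with 15) and comes back at 16. C2 takes no part in the rearrangement and the Eu(III) catalyst is not basic; the ee is checked by chiral HPLC before step 8.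

**Step 3 (para-Claisen–Cope on 6).** The ortho dienone may tautomerise before the Cope shift and give the 6-(1,1-dimethylallyl) isomer. Fallback: install the prenyl group by cross-coupling instead. Chromone 4 is protected with MOMCl/NaH (DMF, 0 °C) to give 7-methoxy-5-(methoxymethoxy)-4H-chromen-4-one F4. NIS (MeCN, rt) iodinates C8, the usual site for 5,7-dialkoxychromones (confirmed by NOE), to give 8-iodo-7-methoxy-5-(methoxymethoxy)-4H-chromen-4-one F5. Stille coupling with tributyl(3-methylbut-2-en-1-yl)stannane (Pd(PPh3)4, DMF, 90 °C) gives 7-methoxy-5-(methoxymethoxy)-8-(3-methylbut-2-en-1-yl)-4H-chromen-4-one F6. 2 M HCl in THF at rt removes the peri MOM group. The fallback sets out from 4 and comes back at 9.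

**Step 6 (pinacol cleavage to 15).** The aryl acetates may be partly lost, or the polar boronic acid may be hard to isolate. Fallback: avoid a separate boronate deprotection. Bromide 12 is borylated under the step 5 conditions with bis(neopentyl glycolato)diboron in place of B2pin2 to give 4-(5,5-dimethyl-1,3,2-dioxaborinan-2-yl)-1,2-phenylene diacetate F7. This ester hydrolyses in the aqueous toluene of step 7 and is used there directly with 9. The fallback sets out from 12 and comes back at 16.

## Further compounds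

F1 | step 7 | 4-[(2S)-7-methoxy-5-[(3-methylbut-2-en-1-yl)oxy]-4-oxo-3,4-dihydro-2H-chromen-2-yl]-1,2-phenylene diacetate | COc1cc(OCC=C(C)C)c2c(c1)O[C@H](c1ccc(OC(C)=O)c(OC(C)=O)c1)CC2=O
F2 | step 7 | 4-[(2S)-7-methoxy-6-(2-methylbut-3-en-2-yl)-4,5-dioxo-3,4,5,6-tetrahydro-2H-chromen-2-yl]-1,2-phenylene diacetate (mixture at C6, not isolated) | COC1=CC2=C(C(=O)C1C(C)(C)C=C)C(=O)C[C@@H](c1ccc(OC(C)=O)c(OC(C)=O)c1)O2
F3 | step 7 | 4-[(2S)-7-methoxy-8-(3-methylbut-2-en-1-yl)-4,5-dioxo-3,4,5,8-tetrahydro-2H-chromen-2-yl]-1,2-phenylene diacetate (mixture at C8, not isolated) | COC1=CC(=O)C2=C(O[C@H](c3ccc(OC(C)=O)c(OC(C)=O)c3)CC2=O)C1CC=C(C)C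
F4 | step 3 | 7-methoxy-5-(methoxymethoxy)-4H-chromen-4-one | COCOc1cc(OC)cc2occc(=O)c12
F5 | step 3 | 8-iodo-7-methoxy-5-(methoxymethoxy)-4H-chromen-4-one | COCOc1cc(OC)c(I)c2occc(=O)c12
F6 | step 3 | 7-methoxy-5-(methoxymethoxy)-8-(3-methylbut-2-en-1-yl)-4H-chromen-4-one | COCOc1cc(OC)c(CC=C(C)C)c2occc(=O)c12
F7 | step 6 | 4-(5,5-dimethyl-1,3,2-dioxaborinan-2-yl)-1,2-phenylene diacetate | CC(=O)Oc1ccc(cc1OC(C)=O)B1OCC(C)(C)CO1
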